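**Retrosynthetic overview**
1. Target ⇐ reductive N–O cleavage of an isoxazoline that masks the C3 ketone/C1 carbinol; the exo-methylene ⇐ HWE (CH2O) on an α-phosphono lactone.
2. Key step: intramolecular nitrile oxide–alkene cycloaddition of a (Z)-enal oxime closes the ten-membered carbocycle and the isoxazoline in one operation (C2–C3 and O–C1 bonds, sets C1).
3. cis-Lactone with C7 and C8 ⇐ 5-exo epoxide opening by a phosphonoacetate tethered on O6 (tether installed by Mitsunobu inversion); the epoxide ⇐ Sharpless epoxidation.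
4. Acyclic chain ⇐ asymmetric alkynylation of an enal with TBS propargyl ether (sets C6), then Red-Al/I2 (sets the C4=C5 geometry); C3 later from CO.
5. Enal with the C10 carbinol ⇐ carboalumination of pent-1-en-4-yne, cross-metathesis, Sharpless epoxidation/reductive opening. Ring order: γ-lactone first, then carbocycle + isoxazoline together, isoxazoline opened last.

Assumption: atom labels C1–C15 follow germacrane numbering of the target (C1 CHOH, C3 C=O, C4=C5, C6 lactone CH–O, C7 ring fusion, C8 CH–O-acyl, C10 C(OH)CH3, C11–C13 lactone, C14 methyl, C15 CH2OH); the target is (1R,4Z,6S,7R,8R,10S) with a (2R)-2-methylbutanoate.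
Assumption: (R,R)-ProPhenol is taken as the antipode that gives the (S)-carbinol in step 5; the (S,S)-ligand is used if the sense is opposite.
Assumption: compounds 18–24 are carried as mixtures of C11 epimers (stereocentre removed in step 13), so C11 is left undefined in their SMILES.

**Step 1**
Reactants: 1 pent-1-en-4-yne
Product: 4 (2E)-3-methylhexa-2,5-dien-1-ol, via alkenylalane 2 (not isolated), via lithium alkenylalanate 3 (not isolated)
Conditions: Me3Al, Cp2ZrCl2 (cat.), CH2Cl2, rt; n-BuLi, THF, −78 → 0 °C; (CH2O)n, rt; aq. HCl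
Reagents that add atoms: trimethylaluminium C[Al](C)C; formaldehyde (from paraformaldehyde) C=O
Why: Negishi Zr-catalysed syn-carboalumination places Me on the internal and Al on the terminal alkyne carbon, and hydroxymethylation of the alanate with retention fixes the (E)-olefin that later defines C10.

**Step 2**
Reactants: 4 (2E)-3-methylhexa-2,5-dien-1-ol; 5 (2E)-but-2-enal
Product: 6 (2E,5E)-7-hydroxy-5-methylhepta-2,5-dienal
Conditions: Hoveyda–Grubbs II (3 mol%), 5 (5 equiv), CH2Cl2, 40 °C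
Reagents that add atoms: none
Why: Olefin cross-metathesis of the terminal (type I) vinyl group with excess crotonaldehyde gives the (E)-enal, while the trisubstituted allylic-alcohol olefin is inert.

**Step 3**
Reactants: 6 (2E,5E)-7-hydroxy-5-methylhepta-2,5-dienal
Product: 7 (2E)-4-[(2S,3S)-3-(hydroxymethyl)-2-methyloxiran-2-yl]but-2-enal
Conditions: Ti(OiPr)4 (10 mol%), L-(+)-DET (12 mol%), TBHP, 4 Å MS, CH2Cl2, −20 °C
Reagents that add atoms: tert-butyl hydroperoxide CC(C)(C)OO
Why: Sharpless asymmetric epoxidation with L-(+)-tartrate gives the (2S,3S)-epoxide (same sense as geraniol), which sets C10 as S; the electron-poor enal is not epoxidised.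

**Step 4**
Reactants: 7 (2E)-4-[(2S,3S)-3-(hydroxymethyl)-2-methyloxiran-2-yl]but-2-enal
Product: 9 (2E,5S)-5-hydroxy-5-methylhepta-2,6-dienal, via epoxy iodide 8 (not isolated)
Conditions: PPh3, imidazole, I2, THF, 0 °C; then Zn dust, EtOH, rt; aq. NH4Cl
Reagents that add atoms: none
Why: Appel-type iodination followed by zinc-induced reductive epoxide opening (β-elimination) gives the tertiary vinyl carbinol without breaking the C10–O bond, so C10 stays S.

**Step 5**
Reactants: 9 (2E,5S)-5-hydroxy-5-methylhepta-2,6-dienal; 10 tert-butyldimethyl(prop-2-yn-1-yloxy)silane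
Product: 12 (3S,5E,7S)-10-[(tert-butyldimethylsilyl)oxy]-3-methyldeca-1,5-dien-8-yne-3,7-diol, via alkynylzinc 11 (not isolated)
Conditions: (R,R)-ProPhenol (20 mol%), Ph3P=O (40 mol%), Me2Zn (4 equiv), toluene, 0 → 4 °C; aq. NH4Cl
Reagents that add atoms: none
Why: Trost Zn-ProPhenol catalytic asymmetric alkynylation adds the alkynylzinc 1,2 to the Re face of the enal and sets the C6 carbinol (7S in this chain) under catalyst control.

**Step 6**
Reactants: 12 (3S,5E,7S)-10-[(tert-butyldimethylsilyl)oxy]-3-methyldeca-1,5-dien-8-yne-3,7-diol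
Product: 14 (3S,5E,7S,8Z)-10-[(tert-butyldimethylsilyl)oxy]-9-iodo-3-methyldeca-1,5,8-triene-3,7-diol, via cyclic alkenylalanate 13 (not isolated)
Conditions: Red-Al (3.5 equiv), THF, 0 °C; then I2, THF, −78 → 0 °C; Rochelle salt
Reagents that add atoms: iodine II
Why: Hydroxyl-directed trans-hydroalumination puts H on C5 and Al on C4, and iodinolysis with retention gives the (Z)-iodoalkene with iodine cis to C6, which is the C4=C5 geometry of the target.

**Step 7**
Reactants: 14 (3S,5E,7S,8Z)-10-[(tert-butyldimethylsilyl)oxy]-9-iodo-3-methyldeca-1,5,8-triene-3,7-diol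
Product: 15 (1R,2Z)-4-[(tert-butyldimethylsilyl)oxy]-1-{(2R,3R)-3-[(2S)-2-hydroxy-2-methylbut-3-en-1-yl]oxiran-2-yl}-3-iodobut-2-en-1-ol
Conditions: Ti(OiPr)4 (1.1 equiv), D-(−)-DIPT (1.3 equiv), TBHP, 4 Å MS, CH2Cl2, −20 °C
Reagents that add atoms: tert-butyl hydroperoxide CC(C)(C)OO
Why: Sharpless epoxidation of the secondary allylic alcohol in the matched sense gives the anti (erythro) 7R,8R-epoxide; the Z-substituted iodoalkene and the tertiary vinyl carbinol react too slowly to compete.

**Step 8**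
Reactants: 15 anti epoxy alcohol (name as in step 7); 16 2-(diethoxyphosphoryl)acetic acid
Product: 17 (1S,2Z)-4-[(tert-butyldimethylsilyl)oxy]-1-{(2S,3R)-3-[(2S)-2-hydroxy-2-methylbut-3-en-1-yl]oxiran-2-yl}-3-iodobut-2-en-1-yl 2-(diethoxyphosphoryl)acetate
Conditions: PPh3, DIAD, toluene/THF, 0 °C → rt
Reagents that add atoms: none
Why: Mitsunobu esterification inverts C6, turning the anti epoxy alcohol into the syn ester required for a cis-lactone, and installs the phosphonoacetate tether in the same step; the tertiary alcohol does not react.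

**Step 9**
Reactants: 17 syn epoxy phosphonoacetate (name as in step 8)
Product: 18 diethyl {(3RS,4R,5R)-5-[(1Z)-3-[(tert-butyldimethylsilyl)oxy]-2-iodoprop-1-en-1-yl]-4-[(1R,3S)-1,3-dihydroxy-3-methylpent-4-en-1-yl]-2-oxooxolan-3-yl}phosphonate
Conditions: DBU (1.5 equiv), LiCl (3 equiv), MeCN, 0 → 40 °C; aq. NH4Cl
Reagents that add atoms: none
Why: Proposed new method: the Li-chelated phosphonoacetate carbanion opens the epoxide at C7 in 5-exo-tet fashion (SN2, inversion at C7, C8–O untouched), giving the cis-lactone and the free C8 alcohol; the closest known reactions are the Roush/Kishi base-induced cyclisation of 2,3-epoxy alcohol carbamates at C2 and the intermolecular epoxide opening by phosphonoacetate anions, and internal proton transfer to the α-phosphono lactone should stop phosphoryl or acyl migration.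

**Step 10**
Reactants: 18 hydroxy phosphono lactone (name as in step 9); 19 (2R)-2-methylbutanoic acid
Product: 20 (1R,3S)-1-{(2R,3R,4RS)-2-[(1Z)-3-[(tert-butyldimethylsilyl)oxy]-2-iodoprop-1-en-1-yl]-4-(diethoxyphosphoryl)-5-oxooxolan-3-yl}-3-hydroxy-3-methylpent-4-en-1-yl (2R)-2-methylbutanoate
Conditions: DCC, DMAP (cat.), CH2Cl2, 0 °C → rt
Reagents that add atoms: none
Why: Steglich esterification acylates the only reactive (secondary, C8) hydroxyl, the tertiary C10 alcohol being inert, and no stereocentre is touched.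

**Step 11**
Reactants: 20 iodoalkenyl lactone ester (name as in step 10)
Product: 22 oxime of the (Z)-enal: as 20 with the iodine replaced by an (E)-CH=N–OH group cis to C6, via enal 21 (not isolated)
Conditions: Pd(PPh3)4 (5 mol%), CO (1 atm), Bu3SnH (slow addition), THF, 50 °C; then NH2OH·HCl, pyridine, EtOH, 0 °C → rt
Reagents that add atoms: carbon monoxide [C-]#[O+]; hydroxylamine hydrochloride NO.Cl
Why: Stille-type reductive carbonylation (formylation) of the vinyl iodide proceeds with retention of geometry, and immediate oxime condensation avoids Z→E isomerisation of the enal.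

**Step 12**
Reactants: 22 (Z)-enal oxime (as in step 11)
Product: 24 isoxazoline-bridged macrocycle (1R,6S,7R,8R,10S): ten-membered carbocycle C1–C10 with C3=N–O–C1 bridge; C4=C5 with C3 cis to C6 and CH2OTBS on C4; cis-fused α-(diethoxyphosphoryl)-γ-lactone on C6/C7; C8 (2R)-2-methylbutanoate; C10 OH/CH3, via nitrile oxide 23 (not isolated)
Conditions: activated MnO2 (10 equiv), CH2Cl2, 35 °C, 22 added by syringe pump over 12 h (final 1 mM)
Reagents that add atoms: none
Why: Intramolecular nitrile oxide–alkene cycloaddition joins the dipole carbon to the terminal CH2 and oxygen to C1 (normal electronic regiochemistry, bridged mode), closing the ten-membered carbocycle and the isoxazoline together; C1 is expected R from attack on the face that keeps the C10–O bond out of the anti position (Houk–Jäger model), and slow addition under neutral conditions suppresses furoxan formation and carbanion side reactions.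

**Step 13**
Reactants: 24 isoxazoline-bridged phosphono lactone (as in step 12)
Product: 25 the corresponding α-methylene lactone (C11=C13H2 in place of CH–P(O)(OEt)2; otherwise as 24)
Conditions: 37% aq. CH2O, K2CO3, THF, 0 °C → rt
Reagents that add atoms: formaldehyde C=O
Why: Horner–Wadsworth–Emmons olefination with formaldehyde converts both C11 epimers into the single exo-methylene lactone under conditions that leave the isoxazoline and the C8 ester intact.

**Step 14**
Reactants: 25 isoxazoline-bridged α-methylene lactone (as in step 13)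
Product: 27 CNP0263726.1 (target), via silyl ether 26 (not isolated)
Conditions: Mo(CO)6 (1.2 equiv), B(OH)3, MeCN/H2O 10:1, 80 °C; then 48% aq. HF, MeCN, 0 °C → rt
Reagents that add atoms: water O
Why: Mo(CO)6-mediated reductive N–O cleavage with in situ imine hydrolysis unmasks the β-hydroxy enone without reducing the olefins, and aqueous HF then removes the TBS ether; no stereocentre is affected.

**Compound list**
1 | pent-1-en-4-yne | C=CCC#C | starting material
2 | dimethyl[(1E)-2-methylpenta-1,4-dien-1-yl]alumane | C[Al](C)/C=C(\C)CC=C | intermediate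
3 | lithium butyl(dimethyl)[(1E)-2-methylpenta-1,4-dien-1-yl]aluminate | [Li+].CCCC[Al-](C)(C)/C=C(\C)CC=C | intermediate
4 | (2E)-3-methylhexa-2,5-dien-1-ol | OC/C=C(\C)CC=C | intermediate
5 | (2E)-but-2-enal (crotonaldehyde) | C/C=C/C=O | starting material
6 | (2E,5E)-7-hydroxy-5-methylhepta-2,5-dienal | OC/C=C(\C)C/C=C/C=O | intermediate
7 | (2E)-4-[(2S,3S)-3-(hydroxymethyl)-2-methyloxiran-2-yl]but-2-enal | OC[C@@H]1O[C@@]1(C)C/C=C/C=O | intermediate
8 | (2E)-4-[(2S,3R)-3-(iodomethyl)-2-methyloxiran-2-yl]but-2-enal | IC[C@@H]1O[C@@]1(C)C/C=C/C=O | intermediate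
9 | (2E,5S)-5-hydroxy-5-methylhepta-2,6-dienal | C=C[C@@](C)(O)C/C=C/C=O | intermediate
10 | tert-butyldimethyl(prop-2-yn-1-yloxy)silane | C#CCO[Si](C)(C)C(C)(C)C | starting material
11 | {3-[(tert-butyldimethylsilyl)oxy]prop-1-yn-1-yl}(methyl)zinc | C[Zn]C#CCO[Si](C)(C)C(C)(C)C | intermediate
12 | (3S,5E,7S)-10-[(tert-butyldimethylsilyl)oxy]-3-methyldeca-1,5-dien-8-yne-3,7-diol | CC(C)(C)[Si](C)(C)OCC#C[C@@H](O)/C=C/C[C@](C)(O)C=C | intermediate
13 | disodium salt of the cyclic alkenyl(alkoxy)bis(2-methoxyethoxy)aluminate of 12 (Al on C4 and O6, C10 alkoxide) | CC(C)(C)[Si](C)(C)OCC1=C[C@H](/C=C/C[C@](C)([O-])C=C)O[Al-]1(OCCOC)OCCOC.[Na+].[Na+] | intermediate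
14 | (3S,5E,7S,8Z)-10-[(tert-butyldimethylsilyl)oxy]-9-iodo-3-methyldeca-1,5,8-triene-3,7-diol | CC(C)(C)[Si](C)(C)OC/C(I)=C/[C@@H](O)/C=C/C[C@](C)(O)C=C | intermediate
15 | (1R,2Z)-4-[(tert-butyldimethylsilyl)oxy]-1-{(2R,3R)-3-[(2S)-2-hydroxy-2-methylbut-3-en-1-yl]oxiran-2-yl}-3-iodobut-2-en-1-ol | CC(C)(C)[Si](C)(C)OC/C(I)=C/[C@@H](O)[C@H]1O[C@@H]1C[C@](C)(O)C=C | intermediate
16 | 2-(diethoxyphosphoryl)acetic acid | CCOP(=O)(CC(=O)O)OCC | starting material
17 | (1S,2Z)-4-[(tert-butyldimethylsilyl)oxy]-1-{(2S,3R)-3-[(2S)-2-hydroxy-2-methylbut-3-en-1-yl]oxiran-2-yl}-3-iodobut-2-en-1-yl 2-(diethoxyphosphoryl)acetate | CC(C)(C)[Si](C)(C)OC/C(I)=C/[C@H](OC(=O)CP(=O)(OCC)OCC)[C@H]1O[C@@H]1C[C@](C)(O)C=C | intermediate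
18 | diethyl {(3RS,4R,5R)-5-[(1Z)-3-[(tert-butyldimethylsilyl)oxy]-2-iodoprop-1-en-1-yl]-4-[(1R,3S)-1,3-dihydroxy-3-methylpent-4-en-1-yl]-2-oxooxolan-3-yl}phosphonate | CC(C)(C)[Si](C)(C)OC/C(I)=C/[C@@H]1OC(=O)C(P(=O)(OCC)OCC)[C@@H]1[C@H](O)C[C@](C)(O)C=C | intermediate
19 | (2R)-2-methylbutanoic acid | CC[C@@H](C)C(=O)O | starting material
20 | (1R,3S)-1-{(2R,3R,4RS)-2-[(1Z)-3-[(tert-butyldimethylsilyl)oxy]-2-iodoprop-1-en-1-yl]-4-(diethoxyphosphoryl)-5-oxooxolan-3-yl}-3-hydroxy-3-methylpent-4-en-1-yl (2R)-2-methylbutanoate | CC(C)(C)[Si](C)(C)OC/C(I)=C/[C@@H]1OC(=O)C(P(=O)(OCC)OCC)[C@@H]1[C@H](OC(=O)[C@H](C)CC)C[C@](C)(O)C=C | intermediate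
21 | (Z)-enal: as 20 with CHO in place of I (CHO cis to C6; 6S,7R,8R,10S) | CC(C)(C)[Si](C)(C)OC/C(C=O)=C/[C@@H]1OC(=O)C(P(=O)(OCC)OCC)[C@@H]1[C@H](OC(=O)[C@H](C)CC)C[C@](C)(O)C=C | intermediate
22 | (E)-aldoxime of 21 (CH=NOH cis to C6) | O/N=C/C(CO[Si](C)(C)C(C)(C)C)=C\[C@@H]1OC(=O)C(P(=O)(OCC)OCC)[C@@H]1[C@H](OC(=O)[C@H](C)CC)C[C@](C)(O)C=C | intermediate
23 | nitrile oxide derived from 22 | CC(C)(C)[Si](C)(C)OC/C(C#[N+][O-])=C/[C@@H]1OC(=O)C(P(=O)(OCC)OCC)[C@@H]1[C@H](OC(=O)[C@H](C)CC)C[C@](C)(O)C=C | intermediate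
24 | (1R,6S,7R,8R,10S)-isoxazoline-bridged ten-membered carbocycle with cis-fused α-(diethoxyphosphoryl)-γ-lactone, C8 (2R)-2-methylbutanoate, C10 OH/CH3, C15 OTBS | CCOP(=O)(OCC)C1C(=O)O[C@H]2/C=C(/CO[Si](C)(C)C(C)(C)C)C3=NO[C@H](C3)[C@@](C)(O)C[C@@H](OC(=O)[C@H](C)CC)[C@@H]12 | intermediate
25 | as 24 with α-methylene lactone (C11=CH2) | C=C1C(=O)O[C@H]2/C=C(/CO[Si](C)(C)C(C)(C)C)C3=NO[C@H](C3)[C@@](C)(O)C[C@@H](OC(=O)[C@H](C)CC)[C@@H]12 | intermediate
26 | 15-O-TBS ether of the target | C=C1C(=O)O[C@H]2/C=C(/CO[Si](C)(C)C(C)(C)C)C(=O)C[C@@H](O)[C@@](C)(O)C[C@@H](OC(=O)[C@H](C)CC)[C@@H]12 | intermediate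
27 | CNP0263726.1, (1R,4Z,6S,7R,8R,10S)-germacranolide 8-(2R)-2-methylbutanoate | C=C1C(=O)O[C@H]2/C=C(/CO)C(=O)C[C@@H](O)[C@@](C)(O)C[C@@H](OC(=O)[C@H](C)CC)[C@@H]12 | target

**Total step count:** 14
**Longest linear sequence:** 14 steps (from 1)

**Steps most likely to fail**

Step 12 (bridged macrocyclic nitrile oxide cycloaddition). The risks are furoxan dimerisation, the fused regiochemistry and the wrong face at C1. Fallback: change the order of ring formation so that the cycloaddition runs on the more flexible epoxide before the lactone exists. It sets out from 17. Reductive carbonylation as in step 11 gives the epoxy enal F1, hydroxylamine gives the epoxy oxime F2, and MnO2 under high dilution gives the epoxy nitrile oxide F3, which cyclises to the isoxazoline-bridged epoxy phosphonoacetate F4. DBU/LiCl then closes the lactone onto C7 to give the macrocyclic hydroxy phosphono lactone F5, and DCC/DMAP acylation with 19 comes back to the route at 24.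

Step 9 (epoxide opening by the tethered phosphonoacetate). The risks are sluggish alkylation and phosphoryl or acyl migration of the C8 alkoxide. Fallback: replace the base-driven anionic alkylation by an acid-driven Mukaiyama-type opening. It sets out from 17. TMSOTf/Et3N gives the bis-silyl ketene acetal F6; BF3·OEt2 in CH2Cl2 at −78 °C activates the epoxide and the ketene acetal carbon attacks C7 with silyl transfer to give the bis-trimethylsilyl lactone F7; citric acid in MeOH removes both TMS groups and comes back to the route at 18.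

Step 11 (reductive carbonylation next to an allylic lactone). The risks are Pd–H cleavage of the allylic C6–O bond and Z→E isomerisation. Fallback: bring in C3 as a hydroxymethyl group without any hydride source. It sets out from 20. Stille coupling with (tributylstannyl)methanol (Pd(PPh3)4, dioxane, 80 °C) gives the allylic alcohol F8; MnO2 oxidises it to the enal 21, which is oximated as before and comes back to the route at 22.

**Further compounds**
F1 | step 12 | epoxy enal (17 with CHO in place of I) | CC(C)(C)[Si](C)(C)OC/C(C=O)=C/[C@H](OC(=O)CP(=O)(OCC)OCC)[C@H]1O[C@@H]1C[C@](C)(O)C=C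
F2 | step 12 | epoxy oxime (E-aldoxime of F1) | O/N=C/C(CO[Si](C)(C)C(C)(C)C)=C\[C@H](OC(=O)CP(=O)(OCC)OCC)[C@H]1O[C@@H]1C[C@](C)(O)C=C
F3 | step 12 | epoxy nitrile oxide from F2 | CC(C)(C)[Si](C)(C)OC/C(C#[N+][O-])=C/[C@H](OC(=O)CP(=O)(OCC)OCC)[C@H]1O[C@@H]1C[C@](C)(O)C=C
F4 | step 12 | isoxazoline-bridged ten-membered carbocycle with C7–C8 epoxide and C6 phosphonoacetate | CCOP(=O)(OCC)CC(=O)O[C@H]1/C=C(/CO[Si](C)(C)C(C)(C)C)C2=NO[C@H](C2)[C@@](C)(O)C[C@H]3O[C@H]13
F5 | step 12 | 8-hydroxy analogue of 24 (no 2-methylbutanoyl group) | CCOP(=O)(OCC)C1C(=O)O[C@H]2/C=C(/CO[Si](C)(C)C(C)(C)C)C3=NO[C@H](C3)[C@@](C)(O)C[C@@H](O)[C@@H]12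
F6 | step 9 | trimethylsilyl ketene acetal of 17 with C10 O-TMS | CC(C)(C)[Si](C)(C)OC/C(I)=C/[C@H](OC(O[Si](C)(C)C)=CP(=O)(OCC)OCC)[C@H]1O[C@@H]1C[C@](C)(O[Si](C)(C)C)C=C
F7 | step 9 | 8,10-bis-O-trimethylsilyl ether of 18 | CC(C)(C)[Si](C)(C)OC/C(I)=C/[C@@H]1OC(=O)C(P(=O)(OCC)OCC)[C@@H]1[C@H](O[Si](C)(C)C)C[C@](C)(O[Si](C)(C)C)C=C
F8 | step 11 | allylic alcohol (20 with CH2OH in place of I) | CC(C)(C)[Si](C)(C)OC/C(CO)=C/[C@@H]1OC(=O)C(P(=O)(OCC)OCC)[C@@H]1[C@H](OC(=O)[C@H](C)CC)C[C@](C)(O)C=C
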